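**Plan**

- Retrosynthetic cuts, in order: the protecting groups; the ester C–O bond between the C2 carboxyl and one (R)-danshensu unit; the C1–C2 bond of ring B; the C3=C4 double bond; the C1–C8a bond between ring A and the diaryl carbinol carbon.
- Forward: ring A (as its catechol acetonide) is joined to the pendant aryl aldehyde at C1, formylated at the ortho position, and olefinated with a phosphonate that already carries the first danshensu ester and an allyl arm; cleavage of the allyl group gives the aldehyde, and ring B closes last.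
- Enabling feature: the pendant aryl on C1 has an OH para to C1, so C1 can become the exocyclic carbon of a para-quinone methide that faces the enolisable C2 across ring B (C1, C2, C3=C4, C4a, C8a; catechol ring A fused at C4a/C8a).
- Stereochemistry: both lactate centres come from (R)-danshensu; C2 is set by a chiral secondary amine and C1 follows as trans from the cyclic transition state.
- Because the C3 ester is already an enantiopure lactate, every unwanted core isomer is a diastereomer and can be separated.

Key step: step 14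

Assumption: (R)-danshensu 10 is used as the free acid; material bought as the sodium salt is acidified and extracted first.
Core numbering follows the target (C1 aryl-bearing, C2, C3=C4, C4a to C8a). "Dan" stands for the (2R)-1-tert-butoxy-3-(2,2-dimethyl-1,3-benzodioxol-5-yl)-1-oxopropan-2-yl group, i.e. the alkyl group of alcohol 13.

**Route**

Step 1
Reactants: 1 3,4-dihydroxybenzaldehyde
Product: 2 3,4-bis(tert-butyldimethylsilyloxy)benzaldehyde
Conditions: TBSCl, imidazole, DMF, rt
Reagents that add atoms: tert-butyldimethylsilyl chloride, CC(C)(C)[Si](C)(C)Cl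
Why: Standard silylation of phenols, which masks both acidic OH groups before the organometallic addition.

Step 2
Reactants: 3 2,2-dimethyl-1,3-benzodioxole
Product: 4 5,6-dibromo-2,2-dimethyl-1,3-benzodioxole
Conditions: NBS (2.2 equiv), DMF, rt
Reagents that add atoms: N-bromosuccinimide, O=C1CCC(=O)N1Br
Why: Electrophilic aromatic bromination in which each ring oxygen directs para, so the two bromines should enter at C5 and C6, and NBS avoids free HBr that could open the acetonide.

Step 3
Reactants: 4 5,6-dibromo-2,2-dimethyl-1,3-benzodioxole; 2 3,4-bis(tert-butyldimethylsilyloxy)benzaldehyde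
Product: 6 (6-bromo-2,2-dimethyl-1,3-benzodioxol-5-yl)[3,4-bis(tert-butyldimethylsilyloxy)phenyl]methanol (racemic), via arylmagnesium chloride 5 (not isolated)
Conditions: i-PrMgCl·LiCl, THF, −15 °C; then 2, −15 °C to rt; aq. NH4Cl
Reagents that add atoms: none
Why: Bromine–magnesium exchange on one bromine of the ortho-dibromide gives an ortho-bromoaryl Grignard reagent that resists aryne formation and undergoes Grignard 1,2-addition to the aldehyde; the carbinol carbon (later C1) is racemic, which is acceptable because it becomes planar in step 14.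

Step 4
Reactants: 6 the bromo diaryl carbinol
Product: 7 triethylsilyl ether of 6 (racemic)
Conditions: TESCl, imidazole, DMAP (cat.), DMF, rt
Reagents that add atoms: chlorotriethylsilane, CC[Si](Cl)(CC)CC
Why: Silylation of the secondary alcohol, which keeps the carbinol oxygen from adding to the acrylate built later and allows its removal together with the aryl silyl ethers in step 13.

Step 5
Reactants: 7 the bromo triethylsilyl ether
Product: 9 6-{[3,4-bis(tert-butyldimethylsilyloxy)phenyl](triethylsilyloxy)methyl}-2,2-dimethyl-1,3-benzodioxole-5-carbaldehyde (racemic), via aryllithium 8 (not isolated)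
Conditions: n-BuLi, THF, −78 °C; then DMF, −78 to 0 °C; aq. NH4Cl
Reagents that add atoms: N,N-dimethylformamide, CN(C)C=O
Why: Bromine–lithium exchange followed by Bouveault formylation with DMF, the low temperature and short lifetime of 8 guarding against silyl migration from oxygen to the lithiated carbon.

Step 6
Reactants: 10 (R)-3-(3,4-dihydroxyphenyl)lactic acid ((R)-danshensu)
Product: 11 (5R)-5-[(2,2-dimethyl-1,3-benzodioxol-5-yl)methyl]-2,2-dimethyl-1,3-dioxolan-4-one
Conditions: 2,2-dimethoxypropane, TsOH·H2O (cat.), benzene, reflux, 4 Å MS in a Soxhlet thimble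
Reagents that add atoms: 2,2-dimethoxypropane, COC(C)(C)OC
Why: Acid-catalysed transketalisation protects the catechol as its acetonide and ties the α-hydroxy acid up as a 1,3-dioxolan-4-one without touching the stereocentre.

Step 7
Reactants: 11 the bis-acetonide
Product: 12 (2R)-3-(2,2-dimethyl-1,3-benzodioxol-5-yl)-2-hydroxypropanoic acid
Conditions: LiOH, THF/H2O, 0 °C; then cold 1 M HCl to pH 3
Reagents that add atoms: lithium hydroxide, [Li+].[OH-]
Why: Saponification of the activated lactone carbonyl of the dioxolanone releases acetone and the α-hydroxy acid, while the aryl ketal is inert to base and to brief contact with cold dilute acid.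

Step 8
Reactants: 12 the acetonide hydroxy acid
Product: 13 tert-butyl (2R)-3-(2,2-dimethyl-1,3-benzodioxol-5-yl)-2-hydroxypropanoate (Dan–OH)
Conditions: O-tert-butyl-N,N'-diisopropylisourea, CH2Cl2, rt
Reagents that add atoms: O-tert-butyl-N,N'-diisopropylisourea, CC(C)N=C(OC(C)(C)C)NC(C)C
Why: Isourea-mediated tert-butyl esterification is selective for the carboxylic acid over the secondary alcohol and needs no strong acid, so the acetonide and the stereocentre are kept.

Step 9
Reactants: 13 Dan–OH; 14 diethylphosphonoacetic acid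
Product: 15 Dan (diethoxyphosphoryl)acetate
Conditions: DCC, DMAP (cat.), CH2Cl2, 0 °C to rt
Reagents that add atoms: none
Why: Steglich esterification acylates the secondary alcohol at oxygen, so the (R) centre is not involved.

Step 10
Reactants: 15 Dan (diethoxyphosphoryl)acetate
Product: 17 Dan 2-(diethoxyphosphoryl)pent-4-enoate (both epimers at the phosphonate carbon), via sodium phosphonate enolate 16 (not isolated)
Conditions: NaH (1.0 equiv), THF, 0 °C; then allyl bromide (1.0 equiv), 0 °C to rt
Reagents that add atoms: allyl bromide, C=CCBr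
Why: C-Alkylation (SN2) of the phosphonate-stabilised carbanion with an allylic halide, in which the single equivalent of base is taken up by the most acidic CH2 so that the lactate centre is not deprotonated, and the new phosphonate-bearing centre is irrelevant because step 11 removes it.

Step 11
Reactants: 17 the allyl phosphonate; 9 the ortho-substituted aryl aldehyde
Product: 19 Dan (2E)-2-[(6-{[3,4-bis(tert-butyldimethylsilyloxy)phenyl](triethylsilyloxy)methyl}-2,2-dimethyl-1,3-benzodioxol-5-yl)methylidene]pent-4-enoate (both carbinol epimers), via sodium phosphonate carbanion 18 (not isolated)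
Conditions: NaH (slightly less than 1 equiv relative to 17), THF, 0 °C; then 9, 0 °C to rt
Reagents that add atoms: none
Why: Horner–Wadsworth–Emmons olefination, in which α-alkyl phosphonoacetates and aromatic aldehydes give mainly the (E)-trisubstituted acrylate with the aryl group trans to the ester and cis to the allyl arm, the geometry that ring closure requires.

Step 12
Reactants: 19 the (E)-allyl acrylate
Product: 20 Dan (2E)-2-[(6-{[3,4-bis(tert-butyldimethylsilyloxy)phenyl](triethylsilyloxy)methyl}-2,2-dimethyl-1,3-benzodioxol-5-yl)methylidene]-4-oxobutanoate (both carbinol epimers)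
Conditions: OsO4 (cat.), NaIO4, 2,6-lutidine, dioxane/H2O, rt
Reagents that add atoms: sodium periodate, [Na+].[O-]I(=O)(=O)=O
Why: Lemieux–Johnson oxidative cleavage takes the monosubstituted terminal alkene in preference to the hindered, electron-poor trisubstituted acrylate double bond and delivers the β,γ-unsaturated aldehyde.

Step 13
Reactants: 20 the silyl-protected aldehyde
Product: 21 Dan (2E)-2-({6-[(3,4-dihydroxyphenyl)(hydroxy)methyl]-2,2-dimethyl-1,3-benzodioxol-5-yl}methylidene)-4-oxobutanoate (both carbinol epimers)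
Conditions: TBAF, AcOH (1:1), THF, 0 °C; short neutral work-up, used without storage
Reagents that add atoms: none
Why: Fluoride-mediated desilylation buffered with acetic acid frees the two phenols and the carbinol without exposing the enolisable aldehyde to base.

Step 14
Reactants: 21 the carbinol aldehyde (both epimers)
Product: 24 Dan (1R,2S)-1-(3,4-dihydroxyphenyl)-2-formyl-6,7-(isopropylidenedioxy)-1,2-dihydronaphthalene-3-carboxylate (trans), via quinone methide aldehyde 22 (not isolated), via quinone methide dienamine 23 (not isolated)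
Conditions: (S)-α,α-diphenylprolinol trimethylsilyl ether (20 mol%), PhCO2H (20 mol%), degassed CHCl3, 0 °C to rt, argon
Reagents that add atoms: none
Why: Proposed new method: benzoic acid assists loss of water from the para-hydroxybenzylic carbinol to give quinone methide 22, the secondary amine condenses with the aldehyde to dienamine 23, the α-carbon C2 of 23 adds to the exocyclic carbon C1 of the quinone methide (a 1,6-addition driven by rearomatisation of the catechol ring), and hydrolysis of the resulting iminium ion releases 24 and the catalyst. The closest known reaction type is the aminocatalytic enantioselective 1,6-addition of aldehydes to para-quinone methides, known between two molecules and with quinone methides generated in the flask; the ring-closing version through a dienamine is the extension proposed here. Ring B closes in a 6-exo-trig mode (enolexo with respect to the enamine), and C1–C2 is the only new skeletal bond. C2 is controlled by the catalyst, whose C(Ph)2OSiMe3 group screens one face of the E, s-trans enamine so that the tethered electrophile bonds to the open Si face, which for the (S)-catalyst corresponds to 2S; C1 is controlled relative to C2 by the half-chair transition state that holds the quinoid ring anti to the enamine unit, giving the trans (1R,2S) isomer from either carbinol epimer because 22 is planar at C1. The step needs α- rather than γ-attack of the dienamine, which the substrate secures because bonding through C4 would create a four-membered ring, and it needs the (E) geometry at C3=C4 from step 11, which places the formylmethyl arm next to the quinone methide. Because the C3 ester carries an enantiopure (R)-lactate unit, any minor core stereoisomer is a diastereomer of 24 and can be removed by chromatography.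

Step 15
Reactants: 24 the cyclised catechol aldehyde
Product: 25 Dan (1R,2S)-1-[3,4-bis(tert-butyldimethylsilyloxy)phenyl]-2-formyl-6,7-(isopropylidenedioxy)-1,2-dihydronaphthalene-3-carboxylate
Conditions: TBSCl, imidazole, CH2Cl2, 0 °C to rt
Reagents that add atoms: tert-butyldimethylsilyl chloride, CC(C)(C)[Si](C)(C)Cl
Why: Silylation of the catechol with a weak base protects the phenols for the oxidation and acylation that follow without epimerising the α-branched aldehyde.

Step 16
Reactants: 25 the bis-silyl aldehyde
Product: 26 (1R,2S)-1-[3,4-bis(tert-butyldimethylsilyloxy)phenyl]-3-(Dan-oxycarbonyl)-6,7-(isopropylidenedioxy)-1,2-dihydronaphthalene-2-carboxylic acid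
Conditions: NaClO2, NaH2PO4, 2-methyl-2-butene, t-BuOH/H2O, 0 °C to rt
Reagents that add atoms: sodium chlorite, [Na+].[O-]Cl=O
Why: Pinnick oxidation converts the aldehyde to the acid under mildly acidic conditions that leave C2, the alkene, the silyl ethers and the ketals unchanged.

Step 17
Reactants: 26 the C2 carboxylic acid; 13 Dan–OH
Product: 27 bis(Dan) (1R,2S)-1-[3,4-bis(tert-butyldimethylsilyloxy)phenyl]-6,7-(isopropylidenedioxy)-1,2-dihydronaphthalene-2,3-dicarboxylate
Conditions: DCC, DMAP (cat.), CH2Cl2, 0 °C to rt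
Reagents that add atoms: none
Why: Steglich esterification joins the second lactate unit by acylation at oxygen, and with the C3 carboxyl already esterified no cyclic anhydride can form, while the trans arrangement at C2 is the thermodynamically preferred one.

Step 18
Reactants: 27 the fully protected diester
Product: 28 bis(Dan) (1R,2S)-1-(3,4-dihydroxyphenyl)-6,7-(isopropylidenedioxy)-1,2-dihydronaphthalene-2,3-dicarboxylate
Conditions: TBAF, AcOH (1:1), THF, 0 °C
Reagents that add atoms: none
Why: Buffered fluoride desilylation removes the two aryl silyl ethers and leaves the esters and C2 untouched.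

Step 19
Reactants: 28 the acetonide tert-butyl ester
Product: 29 rabdosiin
Conditions: TFA/H2O (9:1), 0 °C to rt, argon; evaporation, reversed-phase purification
Reagents that add atoms: none
Why: Acidolysis hydrolyses the three catechol acetonides and cleaves the two tert-butyl esters in one operation, conditions under which the secondary alkyl ester linkages and all four stereocentres should persist.

**Compound list**

1 | 3,4-dihydroxybenzaldehyde | O=Cc1ccc(O)c(O)c1 | starting material
2 | 3,4-bis(tert-butyldimethylsilyloxy)benzaldehyde | O=Cc1ccc(O[Si](C)(C)C(C)(C)C)c(O[Si](C)(C)C(C)(C)C)c1 | intermediate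
3 | 2,2-dimethyl-1,3-benzodioxole | CC1(C)Oc2ccccc2O1 | starting material
4 | 5,6-dibromo-2,2-dimethyl-1,3-benzodioxole | CC1(C)Oc2cc(Br)c(Br)cc2O1 | intermediate
5 | (6-bromo-2,2-dimethyl-1,3-benzodioxol-5-yl)magnesium chloride (LiCl complex) | CC1(C)Oc2cc(Br)c([Mg]Cl)cc2O1 | intermediate
6 | (6-bromo-2,2-dimethyl-1,3-benzodioxol-5-yl)[3,4-bis(tert-butyldimethylsilyloxy)phenyl]methanol, racemic | CC1(C)Oc2cc(Br)c(C(O)c3ccc(O[Si](C)(C)C(C)(C)C)c(O[Si](C)(C)C(C)(C)C)c3)cc2O1 | intermediate
7 | triethylsilyl ether of 6, racemic | CC1(C)Oc2cc(Br)c(C(O[Si](CC)(CC)CC)c3ccc(O[Si](C)(C)C(C)(C)C)c(O[Si](C)(C)C(C)(C)C)c3)cc2O1 | intermediate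
8 | aryllithium from 7 (lithium in place of bromine) | CC1(C)Oc2cc([Li])c(C(O[Si](CC)(CC)CC)c3ccc(O[Si](C)(C)C(C)(C)C)c(O[Si](C)(C)C(C)(C)C)c3)cc2O1 | intermediate
9 | 6-{[3,4-bis(tert-butyldimethylsilyloxy)phenyl](triethylsilyloxy)methyl}-2,2-dimethyl-1,3-benzodioxole-5-carbaldehyde, racemic | CC1(C)Oc2cc(C=O)c(C(O[Si](CC)(CC)CC)c3ccc(O[Si](C)(C)C(C)(C)C)c(O[Si](C)(C)C(C)(C)C)c3)cc2O1 | intermediate
10 | (R)-3-(3,4-dihydroxyphenyl)lactic acid, (R)-danshensu | O[C@H](Cc1ccc(O)c(O)c1)C(=O)O | starting material
11 | (5R)-5-[(2,2-dimethyl-1,3-benzodioxol-5-yl)methyl]-2,2-dimethyl-1,3-dioxolan-4-one | CC1(C)O[C@H](Cc2ccc3OC(C)(C)Oc3c2)C(=O)O1 | intermediate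
12 | (2R)-3-(2,2-dimethyl-1,3-benzodioxol-5-yl)-2-hydroxypropanoic acid | O[C@H](Cc1ccc2OC(C)(C)Oc2c1)C(=O)O | intermediate
13 | tert-butyl (2R)-3-(2,2-dimethyl-1,3-benzodioxol-5-yl)-2-hydroxypropanoate (Dan–OH) | O[C@H](Cc1ccc2OC(C)(C)Oc2c1)C(=O)OC(C)(C)C | intermediate
14 | diethylphosphonoacetic acid | CCOP(=O)(OCC)CC(=O)O | starting material
15 | Dan (diethoxyphosphoryl)acetate | CCOP(=O)(OCC)CC(=O)O[C@H](Cc1ccc2OC(C)(C)Oc2c1)C(=O)OC(C)(C)C | intermediate
16 | sodium enolate of 15 (carbanion at the phosphonate carbon) | CCOP(=O)(OCC)[CH-]C(=O)O[C@H](Cc1ccc2OC(C)(C)Oc2c1)C(=O)OC(C)(C)C.[Na+] | intermediate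
17 | Dan 2-(diethoxyphosphoryl)pent-4-enoate, both epimers at the phosphonate carbon | CCOP(=O)(OCC)C(CC=C)C(=O)O[C@H](Cc1ccc2OC(C)(C)Oc2c1)C(=O)OC(C)(C)C | intermediate
18 | sodium carbanion of 17 at the phosphonate carbon | CCOP(=O)(OCC)[C-](CC=C)C(=O)O[C@H](Cc1ccc2OC(C)(C)Oc2c1)C(=O)OC(C)(C)C.[Na+] | intermediate
19 | Dan (2E)-2-[(6-{[3,4-bis(tert-butyldimethylsilyloxy)phenyl](triethylsilyloxy)methyl}-2,2-dimethyl-1,3-benzodioxol-5-yl)methylidene]pent-4-enoate, both carbinol epimers | C=CC/C(C(=O)O[C@H](Cc1ccc2OC(C)(C)Oc2c1)C(=O)OC(C)(C)C)=C\c1cc2OC(C)(C)Oc2cc1C(O[Si](CC)(CC)CC)c1ccc(O[Si](C)(C)C(C)(C)C)c(O[Si](C)(C)C(C)(C)C)c1 | intermediate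
20 | Dan (2E)-2-[(6-{[3,4-bis(tert-butyldimethylsilyloxy)phenyl](triethylsilyloxy)methyl}-2,2-dimethyl-1,3-benzodioxol-5-yl)methylidene]-4-oxobutanoate, both carbinol epimers | O=CC/C(C(=O)O[C@H](Cc1ccc2OC(C)(C)Oc2c1)C(=O)OC(C)(C)C)=C\c1cc2OC(C)(C)Oc2cc1C(O[Si](CC)(CC)CC)c1ccc(O[Si](C)(C)C(C)(C)C)c(O[Si](C)(C)C(C)(C)C)c1 | intermediate
21 | Dan (2E)-2-({6-[(3,4-dihydroxyphenyl)(hydroxy)methyl]-2,2-dimethyl-1,3-benzodioxol-5-yl}methylidene)-4-oxobutanoate, both carbinol epimers (precursor of the key step) | O=CC/C(C(=O)O[C@H](Cc1ccc2OC(C)(C)Oc2c1)C(=O)OC(C)(C)C)=C\c1cc2OC(C)(C)Oc2cc1C(O)c1ccc(O)c(O)c1 | intermediate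
22 | Dan (2E)-2-({6-[(3-hydroxy-4-oxocyclohexa-2,5-dien-1-ylidene)methyl]-2,2-dimethyl-1,3-benzodioxol-5-yl}methylidene)-4-oxobutanoate (para-quinone methide) | O=CC/C(C(=O)O[C@H](Cc1ccc2OC(C)(C)Oc2c1)C(=O)OC(C)(C)C)=C\c1cc2OC(C)(C)Oc2cc1C=C1C=CC(=O)C(O)=C1 | intermediate
23 | dienamine of 22 with (S)-α,α-diphenylprolinol trimethylsilyl ether (E enamine, pyrrolidine nitrogen on the former aldehyde carbon) | C[Si](C)(C)OC(c1ccccc1)(c1ccccc1)[C@@H]1CCCN1/C=C/C(C(=O)O[C@H](Cc1ccc2OC(C)(C)Oc2c1)C(=O)OC(C)(C)C)=C\c1cc2OC(C)(C)Oc2cc1C=C1C=CC(=O)C(O)=C1 | intermediate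
24 | Dan (1R,2S)-1-(3,4-dihydroxyphenyl)-2-formyl-6,7-(isopropylidenedioxy)-1,2-dihydronaphthalene-3-carboxylate, trans (product of the key step) | O=C(O[C@H](Cc1ccc2OC(C)(C)Oc2c1)C(=O)OC(C)(C)C)C1=Cc2cc3OC(C)(C)Oc3cc2[C@@H](c2ccc(O)c(O)c2)[C@@H]1C=O | intermediate
25 | Dan (1R,2S)-1-[3,4-bis(tert-butyldimethylsilyloxy)phenyl]-2-formyl-6,7-(isopropylidenedioxy)-1,2-dihydronaphthalene-3-carboxylate | O=C(O[C@H](Cc1ccc2OC(C)(C)Oc2c1)C(=O)OC(C)(C)C)C1=Cc2cc3OC(C)(C)Oc3cc2[C@@H](c2ccc(O[Si](C)(C)C(C)(C)C)c(O[Si](C)(C)C(C)(C)C)c2)[C@@H]1C=O | intermediate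
26 | (1R,2S)-1-[3,4-bis(tert-butyldimethylsilyloxy)phenyl]-3-(Dan-oxycarbonyl)-6,7-(isopropylidenedioxy)-1,2-dihydronaphthalene-2-carboxylic acid | O=C(O[C@H](Cc1ccc2OC(C)(C)Oc2c1)C(=O)OC(C)(C)C)C1=Cc2cc3OC(C)(C)Oc3cc2[C@@H](c2ccc(O[Si](C)(C)C(C)(C)C)c(O[Si](C)(C)C(C)(C)C)c2)[C@@H]1C(=O)O | intermediate
27 | bis(Dan) (1R,2S)-1-[3,4-bis(tert-butyldimethylsilyloxy)phenyl]-6,7-(isopropylidenedioxy)-1,2-dihydronaphthalene-2,3-dicarboxylate | O=C(O[C@H](Cc1ccc2OC(C)(C)Oc2c1)C(=O)OC(C)(C)C)C1=Cc2cc3OC(C)(C)Oc3cc2[C@@H](c2ccc(O[Si](C)(C)C(C)(C)C)c(O[Si](C)(C)C(C)(C)C)c2)[C@@H]1C(=O)O[C@H](Cc1ccc2OC(C)(C)Oc2c1)C(=O)OC(C)(C)C | intermediate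
28 | bis(Dan) (1R,2S)-1-(3,4-dihydroxyphenyl)-6,7-(isopropylidenedioxy)-1,2-dihydronaphthalene-2,3-dicarboxylate | O=C(O[C@H](Cc1ccc2OC(C)(C)Oc2c1)C(=O)OC(C)(C)C)C1=Cc2cc3OC(C)(C)Oc3cc2[C@@H](c2ccc(O)c(O)c2)[C@@H]1C(=O)O[C@H](Cc1ccc2OC(C)(C)Oc2c1)C(=O)OC(C)(C)C | intermediate
29 | rabdosiin | O=C(O[C@H](Cc1ccc(O)c(O)c1)C(=O)O)C1=Cc2cc(O)c(O)cc2[C@@H](c2ccc(O)c(O)c2)[C@@H]1C(=O)O[C@H](Cc1ccc(O)c(O)c1)C(=O)O | target

**Step count**

Total: 19 steps. Longest linear sequence: 14 steps (steps 6 to 19, from (R)-danshensu 10).

**Steps most likely to fail**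

Step 14. The quinone methide may be consumed before the dienamine reaches it: by re-addition of water or the amine, by attack of an electron-rich arene of a second molecule, or by the carbinol oxygen closing onto the acrylate before ionisation. Acid-only closure through the enol would escape the catalyst and erode facial selectivity, and the α-branched product iminium may hydrolyse slowly and stall turnover. The fallback uses known chemistry and sets out from aldehyde 20. TBSOTf and Et3N in CH2Cl2 at −78 °C should give the tert-butyldimethylsilyl dienol ether F1. Catalytic TMSOTf in CH2Cl2 at −78 °C is then expected to ionise the doubly benzylic triethylsilyl ether to a diarylmethyl cation, which the silyl dienol ether captures through its α-carbon (Lewis-acid SN1 alkylation of a silyl enol ether, Mukaiyama type). This forms the same C1–C2 bond, closes ring B and leaves the aryl silyl ethers in place. No catalyst controls the absolute sense in this variant; the trans isomers should dominate and, being diastereomers through the lactate ester, are separated by chromatography. The (1R,2S) isomer is compound 25, where the route is rejoined.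

Step 11. Addition of the hindered α-allyl phosphonate carbanion to the ortho-substituted, electron-rich aldehyde may be slow and give poor E/Z selectivity. The long-lived carbanion may instead attack the neighbouring tert-butyl ester in a Dieckmann-type closure, or epimerise the lactate centre. The fallback sets out from alcohol 13. Addition of 13 to (triphenylphosphoranylidene)ketene in toluene at 80 °C should give the stabilised phosphorane F2. NBS in CH2Cl2 at −20 °C followed by K2CO3 converts it in the flask into the bromo phosphorane F3. Wittig reaction of F3 with aldehyde 9 is expected to give the (Z)-α-bromoacrylate F4, with the aryl group trans to the ester. Stille coupling of F4 with allyltributylstannane (Pd(PPh3)4, CuI, DMF, 50 °C) replaces bromine by allyl with retention of the alkene geometry and returns to the route at compound 19.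

Step 17. Acyl transfer from the hindered, activated C2 acid to the hindered secondary alcohol may be slower than rearrangement to the N-acylurea, or slower than ketene formation from the acylpyridinium ion. Ketene formation would scramble C2 or move the double bond. The fallback makes the carboxylate the nucleophile, so the acid is never activated. It sets out from alcohol 13: an Appel reaction (CBr4, PPh3, CH2Cl2, 0 °C) should give, with inversion, the (S)-bromide F5. The caesium salt of acid 26 (Cs2CO3, DMF, rt) displaces bromide from F5 in an SN2 reaction with a second inversion, restoring the (R) configuration and returning to the route at compound 27.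

Further compounds

F1 | step 14 | Dan (2E)-2-[(6-{[3,4-bis(tert-butyldimethylsilyloxy)phenyl](triethylsilyloxy)methyl}-2,2-dimethyl-1,3-benzodioxol-5-yl)methylidene]-4-(tert-butyldimethylsilyloxy)but-3-enoate (silyl dienol ether) | CC(C)(C)[Si](C)(C)OC=C/C(C(=O)O[C@H](Cc1ccc2OC(C)(C)Oc2c1)C(=O)OC(C)(C)C)=C\c1cc2OC(C)(C)Oc2cc1C(O[Si](CC)(CC)CC)c1ccc(O[Si](C)(C)C(C)(C)C)c(O[Si](C)(C)C(C)(C)C)c1
F2 | step 11 | Dan (triphenylphosphoranylidene)acetate | O=C(C=P(c1ccccc1)(c1ccccc1)c1ccccc1)O[C@H](Cc1ccc2OC(C)(C)Oc2c1)C(=O)OC(C)(C)C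
F3 | step 11 | Dan bromo(triphenylphosphoranylidene)acetate | O=C(C(Br)=P(c1ccccc1)(c1ccccc1)c1ccccc1)O[C@H](Cc1ccc2OC(C)(C)Oc2c1)C(=O)OC(C)(C)C
F4 | step 11 | Dan (2Z)-2-bromo-3-(6-{[3,4-bis(tert-butyldimethylsilyloxy)phenyl](triethylsilyloxy)methyl}-2,2-dimethyl-1,3-benzodioxol-5-yl)prop-2-enoate | Br/C(C(=O)O[C@H](Cc1ccc2OC(C)(C)Oc2c1)C(=O)OC(C)(C)C)=C\c1cc2OC(C)(C)Oc2cc1C(O[Si](CC)(CC)CC)c1ccc(O[Si](C)(C)C(C)(C)C)c(O[Si](C)(C)C(C)(C)C)c1
F5 | step 17 | tert-butyl (2S)-2-bromo-3-(2,2-dimethyl-1,3-benzodioxol-5-yl)propanoate | Br[C@@H](Cc1ccc2OC(C)(C)Oc2c1)C(=O)OC(C)(C)C
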